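**Retrosynthetic overview**

1. Last operation: cleavage of a silyl ether on the C5 oxygen of the chromene, the only protecting group in the route.
2. Key disconnection: the bond from the bridging CH2 to aromatic C6 of the chromene, cut together with the pyran ring (O1–C2 and C4–C4a). In the forward direction a filicinic enone methide is trapped by a monocyclic aryl 1,1-dimethylpropargyl ether, and the same heating takes that ether through Claisen rearrangement, 1,5-hydrogen shift and oxa-6π closure.
3. Enabling feature: the bridging CH2 hangs on C4 of the filicinic ring, between the enolised carbonyl carbons C3 and C5 (a vinylogous acid), so a CH2–NMe2 group at C4 is expelled as a 2-methylene-1,3-dione. On the other half, O1 sits next to acyl-bearing C8 and the C5 oxygen is silylated, so the ether can only rearrange to C4a, only O1 can close the pyran, and only C6 (ortho to the free C7 hydroxyl) is open to the methide.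
4. Both halves come from one isobutyrylphloroglucinol: dearomative gem-dimethylation then aminomethylation for the filicinic half; para-O-silylation then ortho-O-propargylation for the aryl half.
5. Ring order: the benzene ring is bought (phloroglucinol); the filicinic ring arises by dearomatisation of one copy of it; the pyran ring is closed last, in the key step.

Key step: step 6

Remark: the enolised β-triketone (filicinic) ring is drawn throughout in the tautomer used for the target; its tautomers interconvert freely and the target has no stereocentre.

**Route**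

Step 1
Reactants: 1 phloroglucinol (benzene-1,3,5-triol); 2 isobutyryl chloride (2-methylpropanoyl chloride)
Product: 3 isobutyrylphloroglucinol [2-methyl-1-(2,4,6-trihydroxyphenyl)propan-1-one]
Conditions: AlCl3 (3 equiv), PhNO2/CH2Cl2, 0 °C to 40 °C; aq. HCl work-up
Reagents that add atoms: none
Why: Friedel–Crafts C-acylation of a threefold-activated arene whose three ring positions are equivalent, the first (aluminium-chelated) acyl group deactivating the ring against a second acylation.

Step 2
Reactants: 3 isobutyrylphloroglucinol
Product: 4 isobutyrylfilicinic acid [3,5-dihydroxy-6,6-dimethyl-2-(2-methylpropanoyl)cyclohexa-2,4-dien-1-one]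
Conditions: NaOMe (3 equiv), MeI (2.2 equiv), MeOH, 0 °C to rt; acidic work-up
Reagents that add atoms: iodomethane (MeI), CI
Why: Dearomative double C-methylation of an acylphloroglucinol (the phenoxide reacts as a vinylogous enolate), in which the second methyl group should enter at the carbon that already carries the first and so lock the ring as the cross-conjugated gem-dimethyl triketone; no stereocentre is formed.

Step 3
Reactants: 4 isobutyrylfilicinic acid
Product: 5 filicinic Mannich base [4-[(dimethylamino)methyl]-3,5-dihydroxy-6,6-dimethyl-2-(2-methylpropanoyl)cyclohexa-2,4-dien-1-one, handled as its zwitterion]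
Conditions: CH2(NMe2)2 (1.5 equiv), CH2Cl2, 0 °C to rt
Reagents that add atoms: N,N,N′,N′-tetramethylmethanediamine, CN(C)CN(C)C
Why: Mannich aminomethylation of a vinylogous acid with an aminal, in which the acidic enol releases the N,N-dimethylmethyleneiminium ion and the only free ring carbon (C4, between the two enolised carbonyls) attacks it; the zwitterion should precipitate, which protects it from elimination.

Step 4
Reactants: 3 isobutyrylphloroglucinol
Product: 6 1-[2,6-dihydroxy-4-(triisopropylsilyloxy)phenyl]-2-methylpropan-1-one
Conditions: TIPSCl (1.05 equiv), imidazole (2.2 equiv), DMF, 0 °C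
Reagents that add atoms: chlorotri(propan-2-yl)silane (TIPSCl), CC(C)[Si](Cl)(C(C)C)C(C)C
Why: Selective O-silylation of a phenol, the 4-hydroxyl being the most acidic and the only one neither hydrogen-bonded to the ketone nor flanked by the branched acyl group, so the bulky silyl chloride should react there first.

Step 5
Reactants: 6 1-[2,6-dihydroxy-4-(triisopropylsilyloxy)phenyl]-2-methylpropan-1-one; 7 3-chloro-3-methylbut-1-yne
Product: 8 1-[2-hydroxy-6-(2-methylbut-3-yn-2-yloxy)-4-(triisopropylsilyloxy)phenyl]-2-methylpropan-1-one
Conditions: DBU (1.6 equiv), CuCl2·2H2O (1 mol %), MeCN, 0 °C to rt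
Reagents that add atoms: none
Why: Copper-catalysed propargylic etherification of a phenol with a tertiary propargylic chloride (substitution through a copper acetylide intermediate), which tolerates hindered phenols; the two hydroxyls are equivalent by symmetry and the one left over is deactivated by chelation to the ketone, so the reaction should stop at the mono-ether.

Step 6
Reactants: 5 filicinic Mannich base; 8 1-[2-hydroxy-6-(2-methylbut-3-yn-2-yloxy)-4-(triisopropylsilyloxy)phenyl]-2-methylpropan-1-one
Product: 13 uliginosin B 5-O-triisopropylsilyl ether, via enone methide 9 (not isolated), via methylene-bridged propargyl ether 10 (not isolated), via allenylphenol 11 (not isolated), via ortho-quinone methide 12 (not isolated)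
Conditions: PhCl, 2,6-lutidine (2 equiv), 80 °C then 125 °C, Ar sweep
Reagents that add atoms: none
Why: At 80 °C zwitterion 5 loses dimethylamine (E1cB) to give enone methide 9, and C3 of phenol 8 adds to its exocyclic CH2 (Michael-type Friedel–Crafts C-alkylation, then re-enolisation) to form the CH2–aryl bond of 10; at 125 °C the ether of 10 undergoes aryl propargyl Claisen rearrangement and enolisation to allenylphenol 11, a 1,5-hydrogen shift from the new hydroxyl to the central allene carbon gives dienone 12, and 12 closes to the 2H-chromene. The closest known reaction types are the Mannich-base (methide) alkylation by which methylene-bridged acylphloroglucinol dimers are assembled and the thermal rearrangement of aryl 1,1-dimethylpropargyl ethers to 2,2-dimethyl-2H-chromenes, here run in one flask. The only ring closed is the pyran, by thermal disrotatory oxa-6π electrocyclisation of the (Z)-configured O=C–C=CH–CH=CMe2 unit of 12 (O–CMe2 bond formation). No stereocentre is created. Site selectivity of the C-alkylation is needed and should be secured because C3 is the only ring CH ortho to the free, ketone-chelated hydroxyl, whereas C5 is walled in by the triisopropylsilyloxy group and the tertiary ether; any molecule that rearranges before it is alkylated keeps a single aromatic CH and converges on the same product. Direction of ring closure and hetero-coupling should be secured because the other ortho carbon of the ether oxygen carries the acyl group and the para oxygen is silylated (only one oxygen can deliver hydrogen and close onto CMe2), and because 5 has no nucleophilic ring carbon left and is used in equimolar amount.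

Step 7
Reactants: 13 uliginosin B 5-O-triisopropylsilyl ether
Product: 14 uliginosin B
Conditions: Bu4NF (1.2 equiv), AcOH (1.5 equiv), THF, 0 °C
Reagents that add atoms: none
Why: Fluoride cleavage of an aryl silyl ether driven by Si–F bond formation, buffered with acetic acid so that the base-sensitive methylene bridge (retro-Michael exchange) and the chromene should stay untouched.

**Compound list**

1 | phloroglucinol (benzene-1,3,5-triol) | Oc1cc(O)cc(O)c1 | starting material
2 | isobutyryl chloride (2-methylpropanoyl chloride) | CC(C)C(Cl)=O | starting material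
3 | isobutyrylphloroglucinol, 2-methyl-1-(2,4,6-trihydroxyphenyl)propan-1-one | CC(C)C(=O)c1c(O)cc(O)cc1O | intermediate
4 | isobutyrylfilicinic acid, 3,5-dihydroxy-6,6-dimethyl-2-(2-methylpropanoyl)cyclohexa-2,4-dien-1-one | CC(C)C(=O)C1=C(O)C=C(O)C(C)(C)C1=O | intermediate
5 | filicinic Mannich base, 4-[(dimethylamino)methyl]-3,5-dihydroxy-6,6-dimethyl-2-(2-methylpropanoyl)cyclohexa-2,4-dien-1-one | CC(C)C(=O)C1=C(O)C(CN(C)C)=C(O)C(C)(C)C1=O | intermediate
6 | 1-[2,6-dihydroxy-4-(triisopropylsilyloxy)phenyl]-2-methylpropan-1-one | CC(C)C(=O)c1c(O)cc(O[Si](C(C)C)(C(C)C)C(C)C)cc1O | intermediate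
7 | 3-chloro-3-methylbut-1-yne | CC(C)(Cl)C#C | starting material
8 | 1-[2-hydroxy-6-(2-methylbut-3-yn-2-yloxy)-4-(triisopropylsilyloxy)phenyl]-2-methylpropan-1-one | CC(C)C(=O)c1c(O)cc(O[Si](C(C)C)(C(C)C)C(C)C)cc1OC(C)(C)C#C | intermediate
9 | enone methide, 5-hydroxy-2,2-dimethyl-6-methylidene-4-(2-methylpropanoyl)cyclohex-4-ene-1,3-dione | CC(C)C(=O)C1=C(O)C(=C)C(=O)C(C)(C)C1=O | intermediate (not isolated)
10 | methylene-bridged propargyl ether, 1-[3-{[2,6-dihydroxy-3,3-dimethyl-5-(2-methylpropanoyl)-4-oxocyclohexa-1,5-dien-1-yl]methyl}-2-hydroxy-6-(2-methylbut-3-yn-2-yloxy)-4-(triisopropylsilyloxy)phenyl]-2-methylpropan-1-one | CC(C)C(=O)c1c(O)c(CC2=C(O)C(C)(C)C(=O)C(C(=O)C(C)C)=C2O)c(O[Si](C(C)C)(C(C)C)C(C)C)cc1OC(C)(C)C#C | intermediate (not isolated)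
11 | allenylphenol, 1-[3-{[2,6-dihydroxy-3,3-dimethyl-5-(2-methylpropanoyl)-4-oxocyclohexa-1,5-dien-1-yl]methyl}-2,6-dihydroxy-5-(3-methylbuta-1,2-dien-1-yl)-4-(triisopropylsilyloxy)phenyl]-2-methylpropan-1-one | CC(C)C(=O)c1c(O)c(CC2=C(O)C(C)(C)C(=O)C(C(=O)C(C)C)=C2O)c(O[Si](C(C)C)(C(C)C)C(C)C)c(C=C=C(C)C)c1O | intermediate (not isolated)
12 | ortho-quinone methide (dienone): compound 11 after transfer of the C6 hydroxyl hydrogen to the central allene carbon, with C6=O and an exocyclic (Z)-3-methylbut-2-en-1-ylidene group at C5, the vinyl group syn to the C6 carbonyl | CC(C)C(=O)C1=C(O)C(CC2=C(O)C(C)(C)C(=O)C(C(=O)C(C)C)=C2O)=C(O[Si](C(C)C)(C(C)C)C(C)C)/C(=C/C=C(C)C)C1=O | intermediate (not isolated)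
13 | uliginosin B 5-O-triisopropylsilyl ether, 3,5-dihydroxy-4-{[7-hydroxy-2,2-dimethyl-8-(2-methylpropanoyl)-5-(triisopropylsilyloxy)-2H-chromen-6-yl]methyl}-6,6-dimethyl-2-(2-methylpropanoyl)cyclohexa-2,4-dien-1-one | CC(C)C(=O)C1=C(O)C(Cc2c(O[Si](C(C)C)(C(C)C)C(C)C)c3c(c(C(=O)C(C)C)c2O)OC(C)(C)C=C3)=C(O)C(C)(C)C1=O | intermediate
14 | uliginosin B, 3,5-dihydroxy-4-{[5,7-dihydroxy-2,2-dimethyl-8-(2-methylpropanoyl)-2H-chromen-6-yl]methyl}-6,6-dimethyl-2-(2-methylpropanoyl)cyclohexa-2,4-dien-1-one | CC(C)C(=O)C1=C(O)C(Cc2c(O)c3c(c(C(=O)C(C)C)c2O)OC(C)(C)C=C3)=C(O)C(C)(C)C1=O | target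

**Step count and risks**

Total steps: 7. Longest linear sequence: 5 steps (1 → 3 → 6 → 8 → 13 → 14; the branch 1 → 3 → 4 → 5 → 13 → 14 is equally long).

Steps most likely to fail:

Step 6. The methide may alkylate the wrong ring carbon (C5, para to the free hydroxyl) or oxygen before the sigmatropic step. The methylene bridge may exchange by retro-Michael cleavage and recombination at 125 °C, giving symmetrical dimers. The silyl group may be lost before ring closure, which would let the pyran close onto the other oxygen. Fallback: set out from 8 and separate the two events. Compound 8 alone is heated (PhCl, 2,6-lutidine, 125 °C) so that the Claisen/electrocyclisation sequence gives 1-[7-hydroxy-2,2-dimethyl-5-(triisopropylsilyloxy)-2H-chromen-8-yl]-2-methylpropan-1-one F1, which has one aromatic CH only. F1 is then alkylated with Mannich base 5 (1,4-dioxane, 80 °C), well below the temperature of bridge exchange, and the route is rejoined at 13.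

Step 5. Etherification of the chelated, doubly flanked hydroxyl by a tertiary electrophile may be slow, with elimination of the chloride to the enyne, C-propargylation and premature rearrangement of the ether competing. Fallback: set out from 6 and leave out the propargyl ether. Excess 6 is C-alkylated once with Mannich base 5 (1,4-dioxane, 80 °C) to give the mono-bridged silyl ether 1-[3-{[2,6-dihydroxy-3,3-dimethyl-5-(2-methylpropanoyl)-4-oxocyclohexa-1,5-dien-1-yl]methyl}-2,6-dihydroxy-4-(triisopropylsilyloxy)phenyl]-2-methylpropan-1-one F2. The pyran ring is then closed with 3-methylbut-2-enal and catalytic ethylenediammonium diacetate (toluene, reflux; Knoevenagel-type condensation followed by oxa-6π electrocyclisation) at the one remaining aromatic CH and its one free neighbouring hydroxyl, which rejoins the route at 13.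

Step 2. Under- and over-methylation (mono-, tri- and O-methylated products) may occur, since each C-methylation leaves an enolate that is still nucleophilic; the gem-dimethyl compound would then be hard to obtain pure. Fallback: set out from isobutyryl chloride 2 and build the gem-dimethyl ring before the acyl group is attached. Double Claisen condensation of commercial 3,3-dimethylpentane-2,4-dione with diethyl carbonate (NaH, THF, reflux) should give filicinic acid (3,5-dihydroxy-4,4-dimethylcyclohexa-2,5-dien-1-one) F3. O-acylation with 2 (Et3N, CH2Cl2, 0 °C) gives the enol ester 5-hydroxy-6,6-dimethyl-3-oxocyclohexa-1,4-dien-1-yl 2-methylpropanoate F4, and DMAP-catalysed O-to-C acyl migration (the standard way to 2-acylcyclohexane-1,3-diones) rejoins the route at 4.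

Further compounds
F1 | step 6 | 1-[7-hydroxy-2,2-dimethyl-5-(triisopropylsilyloxy)-2H-chromen-8-yl]-2-methylpropan-1-one | CC(C)C(=O)c1c(O)cc(O[Si](C(C)C)(C(C)C)C(C)C)c2C=CC(C)(C)Oc12
F2 | step 5 | 1-[3-{[2,6-dihydroxy-3,3-dimethyl-5-(2-methylpropanoyl)-4-oxocyclohexa-1,5-dien-1-yl]methyl}-2,6-dihydroxy-4-(triisopropylsilyloxy)phenyl]-2-methylpropan-1-one | CC(C)C(=O)c1c(O)cc(O[Si](C(C)C)(C(C)C)C(C)C)c(CC2=C(O)C(C)(C)C(=O)C(C(=O)C(C)C)=C2O)c1O
F3 | step 2 | filicinic acid, 3,5-dihydroxy-4,4-dimethylcyclohexa-2,5-dien-1-one | CC1(C)C(O)=CC(=O)C=C1O
F4 | step 2 | 5-hydroxy-6,6-dimethyl-3-oxocyclohexa-1,4-dien-1-yl 2-methylpropanoate | CC(C)C(=O)OC1=CC(=O)C=C(O)C1(C)C
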